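**Plan**

- Retrosynthetic cuts, in this order: the C3=C4 olefin of ring A's pyran (ring-closing metathesis); the O1–C2 ether bond of ring A (O-tert-allylation of a phenol); the bond from the bridging CH to C8 of ring A (Friedel–Crafts addition to a ring B ortho-quinone methide); the pyran of ring B (prenal annulation of phloroacetophenone).
- Forward: the ring B chromene is made first, with its C5 oxygen masked as a methoxymethyl ether, which also forces the 8-acetyl regiochemistry. C6 of ring B is then armed with a 1-hydroxyethyl group and joined to 2-allyl-3,5-dimethoxyphenol. Allyl is moved to propenyl, the phenol is O-alkylated, metathesis closes the pyran of ring A last, and the acetal is removed.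
- Enabling feature: in ring A the oxygen-bearing carbon C8a lies between C8 (bridge) and C4a (which carries C4), and C3=C4 is a cis olefin in a six-membered ring between aryl C4a and the quaternary C2. One phenol OH therefore directs the ortho C–C union, is the Claisen origin of the C4 carbon on its other side, and finally becomes O1. This fixes the 8-linked (not 6-linked) chromene.
- Stereochemistry: the only stereocenter (the bridging CH) is set in the union, by chiral phosphoric acid control of the face of the planar quinone methide. No later step touches it.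

Key step: step 10

Remark: the sense of induction in step 7 is assumed; (R)-TRIP is written, and its mirror image is to be used if the addition favours the other face.
Remark: the bridging carbon keeps one spatial arrangement from 14 to 18; its descriptor reads S in 14 and 15 and R from 16 on only because O-alkylation of ring A changes the ligand ranking.
Remark: tert-butyl 2-methylbut-3-en-2-yl carbonate and (R)-TRIP are taken as purchasable reagents.

**Route**

Step 1
Reactants: 1 1-(2,4,6-trihydroxyphenyl)ethanone
Product: 2 1-[2,6-dihydroxy-4-(methoxymethoxy)phenyl]ethanone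
Conditions: MOMCl (1.0 equiv), K2CO3, acetone, 0 °C → rt
Reagents that add atoms: chloromethyl methyl ether, COCCl
Why: Williamson-type O-alkylation; the 4-hydroxyl is the most acidic and the only one not hydrogen-bonded to the acetyl group, so one equivalent of the chloride should protect it selectively.

Step 2
Reactants: 2 1-[2,6-dihydroxy-4-(methoxymethoxy)phenyl]ethanone; 3 3-methylbut-2-enal
Product: 5 1-[7-hydroxy-5-(methoxymethoxy)-2,2-dimethyl-2H-chromen-8-yl]ethanone, via oxatriene 4 (not isolated)
Conditions: ethylenediammonium diacetate (20 mol%), PhMe, 100 °C; 3 (1.2 equiv)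
Reagents that add atoms: none
Why: Amine-salt catalysed formal [3+3] annulation (Knoevenagel-type C-alkylation, loss of water to oxatriene 4, oxa-6π electrocyclisation); with the para oxygen blocked, only one of the two symmetry-equivalent ortho hydroxyls can close the pyran, which places the acetyl group at C8.

Step 3
Reactants: 5 1-[7-hydroxy-5-(methoxymethoxy)-2,2-dimethyl-2H-chromen-8-yl]ethanone
Product: 7 8-acetyl-7-hydroxy-5-(methoxymethoxy)-2,2-dimethyl-2H-chromene-6-carbaldehyde, via benzylic alcohol 6 (not isolated)
Conditions: MgCl2, Et3N, (CH2O)n, MeCN, 70 °C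
Reagents that add atoms: formaldehyde (from paraformaldehyde), C=O
Why: Casnati–Skattebøl ortho-formylation; the magnesium phenoxide directs formaldehyde to C6, the only free ring position and ortho to the hydroxyl, and hydroxymethyl compound 6 is oxidised by a second formaldehyde through hydride transfer.

Step 4
Reactants: 7 8-acetyl-7-hydroxy-5-(methoxymethoxy)-2,2-dimethyl-2H-chromene-6-carbaldehyde
Product: 8 1-[7-hydroxy-6-(1-hydroxyethyl)-5-(methoxymethoxy)-2,2-dimethyl-2H-chromen-8-yl]ethanone (racemic, used crude at once)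
Conditions: MeMgBr (2.5 equiv), THF, −78 → −30 °C; pH 7 buffer
Reagents that add atoms: methylmagnesium bromide, C[Mg]Br
Why: Grignard 1,2-addition; after deprotonation of the phenol the aldehyde is far more electrophilic than the hindered aryl ketone conjugated to the phenoxide, so methyl should add to the formyl group only, and the racemic carbinol center is erased in step 7.

Step 5
Reactants: 9 3,5-dimethoxyphenol
Product: 10 1-(allyloxy)-3,5-dimethoxybenzene
Conditions: allyl bromide, K2CO3, acetone, 56 °C
Reagents that add atoms: allyl bromide, C=CCBr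
Why: Williamson ether synthesis of the phenoxide with a primary allylic bromide.

Step 6
Reactants: 10 1-(allyloxy)-3,5-dimethoxybenzene
Product: 12 2-allyl-3,5-dimethoxyphenol, via dienone 11 (not isolated)
Conditions: PhNEt2, 190 °C
Reagents that add atoms: none
Why: Aromatic Claisen rearrangement ([3,3]) to one of the two equivalent free ortho positions, then tautomerisation of dienone 11, which places the allyl group unambiguously next to the hydroxyl.

Step 7
Reactants: 8 1-[7-hydroxy-6-(1-hydroxyethyl)-5-(methoxymethoxy)-2,2-dimethyl-2H-chromen-8-yl]ethanone; 12 2-allyl-3,5-dimethoxyphenol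
Product: 14 1-[6-[(1S)-1-(3-allyl-2-hydroxy-4,6-dimethoxyphenyl)ethyl]-7-hydroxy-5-(methoxymethoxy)-2,2-dimethyl-2H-chromen-8-yl]ethanone, via quinone methide 13 (not isolated)
Conditions: (R)-TRIP [(R)-3,3'-bis(2,4,6-triisopropylphenyl)-1,1'-binaphthyl-2,2'-diyl hydrogen phosphate] (10 mol%), 4 Å MS, CH2Cl2, −40 °C; 12 (1.5 equiv), 8 added slowly
Reagents that add atoms: none
Why: Chiral phosphoric acid catalysed Friedel–Crafts (conjugate) addition; loss of water from 8 gives the planar, electron-poor ring B ortho-quinone methide 13, and the catalyst, hydrogen-bonded to the methide carbonyl and to the OH of 12, should deliver the ortho carbon C6 of 12 (para attack lacks this hydrogen bond) to one face of the ethylidene carbon, which sets the stereocenter.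

Step 8
Reactants: 14 1-[6-[(1S)-1-(3-allyl-2-hydroxy-4,6-dimethoxyphenyl)ethyl]-7-hydroxy-5-(methoxymethoxy)-2,2-dimethyl-2H-chromen-8-yl]ethanone
Product: 15 1-[7-hydroxy-6-[(1S)-1-[2-hydroxy-4,6-dimethoxy-3-[(E)-prop-1-enyl]phenyl]ethyl]-5-(methoxymethoxy)-2,2-dimethyl-2H-chromen-8-yl]ethanone
Conditions: RuHCl(CO)(PPh3)3 (5 mol%), PhMe, 70 °C
Reagents that add atoms: none
Why: Ruthenium hydride catalysed olefin isomerisation (hydrometalation/β-hydride elimination) should move the allyl double bond into conjugation with ring A; the pyran olefin of ring B cannot migrate because C2 is quaternary, and the bridging CH is not allylic.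

Step 9
Reactants: 15 1-[7-hydroxy-6-[(1S)-1-[2-hydroxy-4,6-dimethoxy-3-[(E)-prop-1-enyl]phenyl]ethyl]-5-(methoxymethoxy)-2,2-dimethyl-2H-chromen-8-yl]ethanone
Product: 16 1-[6-[(1R)-1-[4,6-dimethoxy-2-(2-methylbut-3-en-2-yloxy)-3-[(E)-prop-1-enyl]phenyl]ethyl]-7-hydroxy-5-(methoxymethoxy)-2,2-dimethyl-2H-chromen-8-yl]ethanone
Conditions: tert-butyl 2-methylbut-3-en-2-yl carbonate (1.2 equiv), Pd(PPh3)4 (5 mol%), THF, 0 °C → rt
Reagents that add atoms: tert-butyl 2-methylbut-3-en-2-yl carbonate, C=CC(C)(C)OC(=O)OC(C)(C)C
Why: Tsuji–Trost O-allylation; zerovalent palladium ionises the tertiary carbonate with loss of CO2, and the ring A phenoxide should attack the more substituted terminus of the 1,1-dimethyl-π-allyl complex to give the tertiary ether, while the ring B hydroxyl stays locked in its hydrogen bond to the acetyl group.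

Step 10
Reactants: 16 1-[6-[(1R)-1-[4,6-dimethoxy-2-(2-methylbut-3-en-2-yloxy)-3-[(E)-prop-1-enyl]phenyl]ethyl]-7-hydroxy-5-(methoxymethoxy)-2,2-dimethyl-2H-chromen-8-yl]ethanone
Product: 17 1-[6-[(1R)-1-(5,7-dimethoxy-2,2-dimethyl-2H-chromen-8-yl)ethyl]-7-hydroxy-5-(methoxymethoxy)-2,2-dimethyl-2H-chromen-8-yl]ethanone
Conditions: second-generation Grubbs catalyst RuCl2(=CHPh)(H2IMes)(PCy3) (5 mol%), CH2Cl2 (0.005 M), 40 °C
Reagents that add atoms: none
Why: Ring-closing olefin metathesis by the Chauvin mechanism: the ruthenium benzylidene should exchange onto the terminal vinyl of the 1,1-dimethylallyl ether, the new carbene adds across the neighbouring propenyl group of ring A ([2+2]), and cycloreversion of the ruthenacyclobutane forms the C3=C4 bond and releases propene. The closest known reaction type is the metathesis closure of 2-(allyloxy)styrenes to 2H-chromenes. The pyran of ring A is closed as a six-membered ring by joining the ether-side CH (C3) to the styrenyl CH (C4), and the ring allows only the cis olefin. No stereocenter is formed, and the bridging CH, which is not allylic and meets neither acid nor base here, should keep its configuration. The step needs ring closure to win over cross-metathesis and to leave ring B's olefin alone: high dilution, the gem-dimethyl group at C2 (Thorpe–Ingold effect) and loss of volatile propene favour closure, and the C3=C4 olefin of ring B is an unstrained cis ring olefin next to a quaternary carbon with no driving force for opening. The chelated phenol, the ketone and the acetal are tolerated by the catalyst.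

Step 11
Reactants: 17 1-[6-[(1R)-1-(5,7-dimethoxy-2,2-dimethyl-2H-chromen-8-yl)ethyl]-7-hydroxy-5-(methoxymethoxy)-2,2-dimethyl-2H-chromen-8-yl]ethanone
Product: 18 1-[6-[(1R)-1-(5,7-dimethoxy-2,2-dimethyl-2H-chromen-8-yl)ethyl]-5,7-dihydroxy-2,2-dimethyl-2H-chromen-8-yl]ethanone
Conditions: 2 M aq. HCl, MeOH, rt
Reagents that add atoms: none
Why: Acid-catalysed acetal exchange with methanol should remove the methoxymethyl group as dimethoxymethane; dilute acid at room temperature is chosen so that the pyran olefins and the acid-sensitive bridging C–C bond between two electron-rich rings are left intact.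

**Compound list**

1 | 1-(2,4,6-trihydroxyphenyl)ethanone | CC(=O)c1c(O)cc(O)cc1O | starting material
2 | 1-[2,6-dihydroxy-4-(methoxymethoxy)phenyl]ethanone | CC(=O)c1c(O)cc(OCOC)cc1O | intermediate
3 | 3-methylbut-2-enal | CC(C)=CC=O | starting material
4 | 2-acetyl-3-hydroxy-5-(methoxymethoxy)-6-(3-methylbut-2-en-1-ylidene)cyclohexa-2,4-dien-1-one | CC(=O)C1=C(O)C=C(OCOC)C(=CC=C(C)C)C1=O | intermediate (not isolated)
5 | 1-[7-hydroxy-5-(methoxymethoxy)-2,2-dimethyl-2H-chromen-8-yl]ethanone | CC(=O)c1c(O)cc(OCOC)c2C=CC(C)(C)Oc12 | intermediate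
6 | 1-[7-hydroxy-6-(hydroxymethyl)-5-(methoxymethoxy)-2,2-dimethyl-2H-chromen-8-yl]ethanone | CC(=O)c1c(O)c(CO)c(OCOC)c2C=CC(C)(C)Oc12 | intermediate (not isolated)
7 | 8-acetyl-7-hydroxy-5-(methoxymethoxy)-2,2-dimethyl-2H-chromene-6-carbaldehyde | CC(=O)c1c(O)c(C=O)c(OCOC)c2C=CC(C)(C)Oc12 | intermediate
8 | 1-[7-hydroxy-6-(1-hydroxyethyl)-5-(methoxymethoxy)-2,2-dimethyl-2H-chromen-8-yl]ethanone (racemic) | CC(=O)c1c(O)c(C(C)O)c(OCOC)c2C=CC(C)(C)Oc12 | intermediate
9 | 3,5-dimethoxyphenol | COc1cc(O)cc(OC)c1 | starting material
10 | 1-(allyloxy)-3,5-dimethoxybenzene | C=CCOc1cc(OC)cc(OC)c1 | intermediate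
11 | 6-allyl-3,5-dimethoxycyclohexa-2,4-dien-1-one | C=CCC1C(=O)C=C(OC)C=C1OC | intermediate (not isolated)
12 | 2-allyl-3,5-dimethoxyphenol | C=CCc1c(O)cc(OC)cc1OC | intermediate
13 | 8-acetyl-6-ethylidene-5-(methoxymethoxy)-2,2-dimethyl-2H-chromen-7(6H)-one | CC=C1C(=O)C(C(C)=O)=C2OC(C)(C)C=CC2=C1OCOC | intermediate (not isolated)
14 | 1-[6-[(1S)-1-(3-allyl-2-hydroxy-4,6-dimethoxyphenyl)ethyl]-7-hydroxy-5-(methoxymethoxy)-2,2-dimethyl-2H-chromen-8-yl]ethanone | COc1cc(OC)c([C@H](C)c2c(OCOC)c3c(c(C(C)=O)c2O)OC(C)(C)C=C3)c(O)c1CC=C | intermediate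
15 | 1-[7-hydroxy-6-[(1S)-1-[2-hydroxy-4,6-dimethoxy-3-[(E)-prop-1-enyl]phenyl]ethyl]-5-(methoxymethoxy)-2,2-dimethyl-2H-chromen-8-yl]ethanone | COc1cc(OC)c([C@H](C)c2c(OCOC)c3c(c(C(C)=O)c2O)OC(C)(C)C=C3)c(O)c1/C=C/C | intermediate
16 | 1-[6-[(1R)-1-[4,6-dimethoxy-2-(2-methylbut-3-en-2-yloxy)-3-[(E)-prop-1-enyl]phenyl]ethyl]-7-hydroxy-5-(methoxymethoxy)-2,2-dimethyl-2H-chromen-8-yl]ethanone | COc1cc(OC)c([C@H](C)c2c(OCOC)c3c(c(C(C)=O)c2O)OC(C)(C)C=C3)c(OC(C)(C)C=C)c1/C=C/C | intermediate
17 | 1-[6-[(1R)-1-(5,7-dimethoxy-2,2-dimethyl-2H-chromen-8-yl)ethyl]-7-hydroxy-5-(methoxymethoxy)-2,2-dimethyl-2H-chromen-8-yl]ethanone | COc1cc(OC)c([C@H](C)c2c(OCOC)c3c(c(C(C)=O)c2O)OC(C)(C)C=C3)c2c1C=CC(C)(C)O2 | intermediate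
18 | 1-[6-[(1R)-1-(5,7-dimethoxy-2,2-dimethyl-2H-chromen-8-yl)ethyl]-5,7-dihydroxy-2,2-dimethyl-2H-chromen-8-yl]ethanone | COc1cc(OC)c([C@H](C)c2c(O)c3c(c(C(C)=O)c2O)OC(C)(C)C=C3)c2c1C=CC(C)(C)O2 | target

**Step count and risks**

Total steps: 11. Longest linear sequence: 9 (steps 1 to 4, then 7 to 11).

Steps most likely to fail:

Step 7. The addition to the planar quinone methide may show poor facial selectivity (methyl against hydrogen is a small difference). Attack through the para carbon of the phenol or a second alkylation may also compete. Fallback: setting out from 8 and 12, the union is run with achiral diphenyl phosphate (CH2Cl2, 0 °C) to give the racemic union product F1, and the enantiomers are separated by preparative chromatography on an amylose tris(3,5-dimethylphenylcarbamate) phase. The route is rejoined at 14.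

Step 9. Attack of the doubly flanked ring A phenoxide at the tertiary terminus of the π-allyl complex may be slow, so that the linear prenyl ether or alkylation of the ring B hydroxyl takes over. Fallback: setting out from 15, copper-catalysed propargylation with 3-chloro-3-methylbut-1-yne (DBU, CuCl2 cat., MeCN, 0 °C) should give the tertiary propargyl ether F2, whose linear cationic electrophile is less demanding in space. Semihydrogenation of the terminal alkyne (H2, Pd/CaCO3 poisoned with Pb(OAc)2, quinoline, EtOAc) then comes back to the route at 16.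

Step 3. Electrophilic substitution at the doubly flanked C6 of the chelated acetophenone may be sluggish, or the hydroxymethyl intermediate may condense to a diarylmethane; the labile carbinol of step 4 may also lose water too early. Fallback: setting out from 5, iodination at C6 with N-iodosuccinimide (MeCN, 0 °C) should give the 6-iodochromene F3. Suzuki–Miyaura coupling with vinylboronic acid pinacol ester (Pd(OAc)2, SPhos, K3PO4, THF/H2O, 60 °C) then gives the 6-vinylchromene F4. Treating F4 and 12 with the phosphoric acid of step 7 (PhMe, rt) protonates the ortho-hydroxystyrene to the same quinone methide 13, so the route is rejoined at 14 without 7 and 8.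

**Further compounds**

F1 | step 7 | racemic 1-[6-[1-(3-allyl-2-hydroxy-4,6-dimethoxyphenyl)ethyl]-7-hydroxy-5-(methoxymethoxy)-2,2-dimethyl-2H-chromen-8-yl]ethanone | COc1cc(OC)c(C(C)c2c(OCOC)c3c(c(C(C)=O)c2O)OC(C)(C)C=C3)c(O)c1CC=C
F2 | step 9 | 1-[6-[(1R)-1-[4,6-dimethoxy-2-(2-methylbut-3-yn-2-yloxy)-3-[(E)-prop-1-enyl]phenyl]ethyl]-7-hydroxy-5-(methoxymethoxy)-2,2-dimethyl-2H-chromen-8-yl]ethanone | COc1cc(OC)c([C@H](C)c2c(OCOC)c3c(c(C(C)=O)c2O)OC(C)(C)C=C3)c(OC(C)(C)C#C)c1/C=C/C
F3 | step 3 | 1-[7-hydroxy-6-iodo-5-(methoxymethoxy)-2,2-dimethyl-2H-chromen-8-yl]ethanone | CC(=O)c1c(O)c(I)c(OCOC)c2C=CC(C)(C)Oc12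
F4 | step 3 | 1-[7-hydroxy-5-(methoxymethoxy)-2,2-dimethyl-6-vinyl-2H-chromen-8-yl]ethanone | CC(=O)c1c(O)c(C=C)c(OCOC)c2C=CC(C)(C)Oc12
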